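**Retrosynthetic overview**

1. The target is (2R,3R)-7-O-geranylfustin, a trans-dihydroflavonol. Chroman-4-one numbering is used (O1, C2, C3, C4, C4a, C5–C8, C8a; ring A is the carbocycle, ring C the pyranone), and geranyl is (2E)-3,7-dimethylocta-2,6-dien-1-yl.
2. Late stage: the three silyl ethers come off last. Before that, ring A is made aromatic by dehydrogenation across C5–C6 of a 5,6-dihydro precursor.
3. Key disconnection: in that precursor the chain O1–C8a=C4a–C4(=O)–C3 of ring C is a vinylogous ester. Cutting C2–C3 and O1–C8a together gives a catechol aldehyde (C2 and O1) and a diene C8a(OSiMe3)=C4a–C4(OSiMe3)=C3H(OSi) built on a cyclohexadiene that already carries the C7 geranyl ether.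
4. The diene comes from cyclohexane-1,3-dione and geraniol (3-geranyloxycyclohexenone) by alpha-prime acylation with a silyloxyacetyl Weinreb amide and two O-silylations.
5. Ring order: the carbocycle is present from the start, ring C closes in the key step, and ring A is aromatised afterwards.

Key step: step 9

Assumption: the catalyst from Ti(OiPr)4 and (S)-BINOL is taken to expose the Si face of the aryl aldehyde, by analogy with its allyl and enol silane additions; if the sense is the reverse, (R)-BINOL is used with no other change.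

**Route**

Step 1
Reactants: 1 cyclohexane-1,3-dione
Product: 2 3-chlorocyclohex-2-en-1-one
Conditions: (COCl)2, DMF (cat.), CH2Cl2, 0 °C → rt
Reagents that add atoms: oxalyl chloride, ClC(=O)C(=O)Cl
Why: Activation of the dione enol as its chlorooxalate (Vilsmeier-type catalysis) followed by chloride addition–elimination is the standard conversion of a cyclic 1,3-dione into the 3-chloro enone.

Step 2
Reactants: 2 3-chlorocyclohex-2-en-1-one; 3 geraniol
Product: 4 3-(geranyloxy)cyclohex-2-en-1-one
Conditions: NaH, THF, 0 °C → rt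
Reagents that add atoms: none
Why: Addition–elimination (vinylogous acyl substitution) of sodium geranoxide at C3 of the beta-chloro enone installs the geranyl ether without acid, so the allylic system is not ionised.

Step 3
Reactants: 5 methyl glycolate
Product: 6 methyl 2-(tert-butyldimethylsilyloxy)acetate
Conditions: t-BuMe2SiCl, imidazole, DMF, rt
Reagents that add atoms: tert-butyldimethylsilyl chloride, CC(C)(C)[Si](C)(C)Cl
Why: Imidazole-promoted O-silylation of a primary alcohol is routine and the bulky silyl group later serves the anti selectivity of the key step.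

Step 4
Reactants: 6 methyl 2-(tert-butyldimethylsilyloxy)acetate
Product: 7 2-(tert-butyldimethylsilyloxy)-N-methoxy-N-methylacetamide
Conditions: MeNH(OMe)·HCl, i-PrMgCl, THF, −20 → 0 °C
Reagents that add atoms: N,O-dimethylhydroxylamine hydrochloride, CNOC.Cl
Why: The magnesium amide of N,O-dimethylhydroxylamine, formed with i-PrMgCl, converts the ester into the Weinreb amide at low temperature and leaves the silyl ether alone.

Step 5
Reactants: 4 3-(geranyloxy)cyclohex-2-en-1-one; 7 2-(tert-butyldimethylsilyloxy)-N-methoxy-N-methylacetamide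
Product: 8 2-(tert-butyldimethylsilyloxy)-1-[4-(geranyloxy)-2-hydroxycyclohexa-1,3-dien-1-yl]ethan-1-one, the enol form of 6-[(tert-butyldimethylsilyloxy)acetyl]-3-(geranyloxy)cyclohex-2-en-1-one
Conditions: LiN(iPr)2 (LDA), THF, −78 °C; then 7, −78 → 0 °C; aq. NH4Cl
Reagents that add atoms: none
Why: Kinetic deprotonation of the vinylogous ester takes place at C6 (alpha-prime) and the lithium enolate is C-acylated by the Weinreb amide in a Claisen-type acylation, the chelated tetrahedral adduct surviving until the quench so that neither over-addition nor proton transfer to the product diketone interferes.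

Step 6
Reactants: 8 the enolised beta-diketone
Product: 9 2-(tert-butyldimethylsilyloxy)-1-[4-(geranyloxy)-2-(trimethylsilyloxy)cyclohexa-1,3-dien-1-yl]ethan-1-one
Conditions: Me3SiCl, Et3N, CH2Cl2, 0 °C → rt; pentane, filtration under Ar
Reagents that add atoms: chlorotrimethylsilane, C[Si](C)(C)Cl
Why: O-silylation of the enolised 1,3-diketone under amine base gives the vinylogous silyl ester, and the regioisomeric O-silyl compound, should it form, converges on the same diene in step 7.

Step 7
Reactants: 9 the mono(trimethylsilyl) enol ether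
Product: 10 1-[(Z)-2-(tert-butyldimethylsilyloxy)-1-(trimethylsilyloxy)ethenyl]-4-(geranyloxy)-2-(trimethylsilyloxy)cyclohexa-1,3-diene
Conditions: LiN(iPr)2 (LDA), THF, −78 °C; then Me3SiCl, −78 → 0 °C; pentane, filtration under Ar, used crude
Reagents that add atoms: chlorotrimethylsilane, C[Si](C)(C)Cl
Why: LDA removes a proton from the CH2 alpha to the ketone (the kinetic site, since neither ring CH2 is alpha to the carbonyl) and O-silylation of the enolate, whose two oxygen substituents lie cis as usual for alpha-oxygenated ketone enolates, gives the (Z)-bis(silyloxy)diene, as in the standard two-stage preparation of 1,3-bis(silyloxy)dienes from 1,3-dicarbonyl compounds.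

Step 8
Reactants: 11 3,4-dihydroxybenzaldehyde
Product: 12 3,4-bis(tert-butyldimethylsilyloxy)benzaldehyde
Conditions: t-BuMe2SiCl, imidazole, DMF, rt
Reagents that add atoms: tert-butyldimethylsilyl chloride, CC(C)(C)[Si](C)(C)Cl
Why: Standard silylation of both phenols masks the catechol against the Lewis acid and the later quinone oxidant.

Step 9
Reactants: 10 the (Z)-bis(silyloxy)diene; 12 3,4-bis(tert-butyldimethylsilyloxy)benzaldehyde
Product: 14 (2R,3R)-2-[3,4-bis(tert-butyldimethylsilyloxy)phenyl]-3-(tert-butyldimethylsilyloxy)-7-(geranyloxy)-2,3,5,6-tetrahydro-4H-chromen-4-one, via O-trimethylsilyl aldol adduct 13 (not isolated)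
Conditions: Ti(OiPr)4 (10 mol%), (S)-BINOL (20 mol%), 4 Å MS, Et2O, −20 °C; then CF3CO2H (0.5 equiv), CH2Cl2, −20 → 0 °C
Reagents that add atoms: none
Why: The Lewis acid formed from Ti(OiPr)4 and (S)-BINOL activates the aldehyde and the dienol ether adds through C3 in a vinylogous Mukaiyama aldol reaction (C2–C3) with silyl transfer to the aldolate oxygen, giving 13. Acid then lets the C2 oxygen add to C8a of the beta-silyloxy enone with loss of hexamethyldisiloxane (O1–C8a), a 6-endo-trig addition–elimination that closes the pyranone ring; the sum is a stepwise hetero-Diels–Alder reaction, the closest known type being the catalytic asymmetric cyclocondensation of 1,3-bis(silyloxy)dienes and 1-alkoxy-3-silyloxydienes with aryl aldehydes to 2-aryl-2,3-dihydropyran-4-ones. A concerted [4+2] is not counted on, because the C8a silyloxy group sits on the inside of the s-cis diene. C2 is set by the chiral catalyst, which must deliver C3 to the Si face of the aldehyde to give 2R. C3 is set in an open antiperiplanar transition state in which the bulky C3 silyloxy group turns away from the titanium-bound carbonyl oxygen, which gives the anti aldol and so the 2,3-trans (3R) ring with both substituents pseudo-equatorial. The step needs attack through C3 and not through C4a or C8, which is secured because C3 is the only unhindered CH terminus that receives electron density from all three enol oxygens while C4a is fully substituted, and the mild Lewis acid and brief dilute acid leave the geranyl dienol ether and the aryl silyl ethers intact.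

Step 10
Reactants: 14 the 5,6-dihydro chromenone
Product: 15 (2R,3R)-2-[3,4-bis(tert-butyldimethylsilyloxy)phenyl]-3-(tert-butyldimethylsilyloxy)-7-(geranyloxy)chroman-4-one
Conditions: DDQ (1.1 equiv), toluene, 0 °C → rt
Reagents that add atoms: none
Why: In this quinone dehydrogenation, hydride abstraction from C5 gives a cation stabilised by O1 and by the C7 ether oxygen (the C6-protonated arene) and loss of the C6 proton aromatises ring A, while C2–H next to the ketone-bearing C3 and the O–CH2 of a geranyl ether on a vinylogous ester are poor hydride donors.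

Step 11
Reactants: 15 the tris(silyl) chroman-4-one
Product: 16 (2R,3R)-2-(3,4-dihydroxyphenyl)-7-(geranyloxy)-3-hydroxychroman-4-one (CNP0508026.1)
Conditions: HF·pyridine, pyridine, THF, 0 °C → rt
Reagents that add atoms: none
Why: Pyridine-buffered HF cleaves the two aryl silyl ethers and the secondary silyl ether by Si–F bond formation under conditions too mild to enolise C3, to open the pyranone ring at C2 or to ionise the geranyl ether.

**Compound list**

1 | cyclohexane-1,3-dione | O=C1CCCC(=O)C1 | starting material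
2 | 3-chlorocyclohex-2-en-1-one | O=C1C=C(Cl)CCC1 | intermediate
3 | geraniol, (2E)-3,7-dimethylocta-2,6-dien-1-ol | CC(C)=CCC/C(C)=C/CO | starting material
4 | 3-(geranyloxy)cyclohex-2-en-1-one | CC(C)=CCC/C(C)=C/COC1=CC(=O)CCC1 | intermediate
5 | methyl glycolate | COC(=O)CO | starting material
6 | methyl 2-(tert-butyldimethylsilyloxy)acetate | COC(=O)CO[Si](C)(C)C(C)(C)C | intermediate
7 | 2-(tert-butyldimethylsilyloxy)-N-methoxy-N-methylacetamide | CON(C)C(=O)CO[Si](C)(C)C(C)(C)C | intermediate
8 | 2-(tert-butyldimethylsilyloxy)-1-[4-(geranyloxy)-2-hydroxycyclohexa-1,3-dien-1-yl]ethan-1-one (enol form of the 6-acyl-3-geranyloxycyclohexenone) | CC(C)=CCC/C(C)=C/COC1=CC(O)=C(CC1)C(=O)CO[Si](C)(C)C(C)(C)C | intermediate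
9 | 2-(tert-butyldimethylsilyloxy)-1-[4-(geranyloxy)-2-(trimethylsilyloxy)cyclohexa-1,3-dien-1-yl]ethan-1-one | CC(C)=CCC/C(C)=C/COC1=CC(O[Si](C)(C)C)=C(CC1)C(=O)CO[Si](C)(C)C(C)(C)C | intermediate
10 | 1-[(Z)-2-(tert-butyldimethylsilyloxy)-1-(trimethylsilyloxy)ethenyl]-4-(geranyloxy)-2-(trimethylsilyloxy)cyclohexa-1,3-diene | CC(C)=CCC/C(C)=C/COC1=CC(O[Si](C)(C)C)=C(CC1)/C(O[Si](C)(C)C)=C/O[Si](C)(C)C(C)(C)C | intermediate
11 | 3,4-dihydroxybenzaldehyde | O=Cc1ccc(O)c(O)c1 | starting material
12 | 3,4-bis(tert-butyldimethylsilyloxy)benzaldehyde | O=Cc1ccc(O[Si](C)(C)C(C)(C)C)c(O[Si](C)(C)C(C)(C)C)c1 | intermediate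
13 | (2R,3R)-3-[3,4-bis(tert-butyldimethylsilyloxy)phenyl]-2-(tert-butyldimethylsilyloxy)-1-[4-(geranyloxy)-2-(trimethylsilyloxy)cyclohexa-1,3-dien-1-yl]-3-(trimethylsilyloxy)propan-1-one | CC(C)=CCC/C(C)=C/COC1=CC(O[Si](C)(C)C)=C(CC1)C(=O)[C@H](O[Si](C)(C)C(C)(C)C)[C@H](O[Si](C)(C)C)c1ccc(O[Si](C)(C)C(C)(C)C)c(O[Si](C)(C)C(C)(C)C)c1 | intermediate
14 | (2R,3R)-2-[3,4-bis(tert-butyldimethylsilyloxy)phenyl]-3-(tert-butyldimethylsilyloxy)-7-(geranyloxy)-2,3,5,6-tetrahydro-4H-chromen-4-one | CC(C)=CCC/C(C)=C/COC1=CC2=C(CC1)C(=O)[C@H](O[Si](C)(C)C(C)(C)C)[C@@H](c1ccc(O[Si](C)(C)C(C)(C)C)c(O[Si](C)(C)C(C)(C)C)c1)O2 | intermediate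
15 | (2R,3R)-2-[3,4-bis(tert-butyldimethylsilyloxy)phenyl]-3-(tert-butyldimethylsilyloxy)-7-(geranyloxy)chroman-4-one | CC(C)=CCC/C(C)=C/COc1ccc2c(c1)O[C@H](c1ccc(O[Si](C)(C)C(C)(C)C)c(O[Si](C)(C)C(C)(C)C)c1)[C@@H](O[Si](C)(C)C(C)(C)C)C2=O | intermediate
16 | (2R,3R)-2-(3,4-dihydroxyphenyl)-7-(geranyloxy)-3-hydroxychroman-4-one | CC(C)=CCC/C(C)=C/COc1ccc2c(c1)O[C@H](c1ccc(O)c(O)c1)[C@@H](O)C2=O | target

**Step count and risks**

Total: 11 steps. Longest linear sequence: 8 steps (steps 1, 2, 5, 6, 7, 9, 10, 11).

Step 9. The aldehyde may be attacked through C4a or C8 instead of C3, the catalyst may turn over slowly at the hindered, oxygen-bearing terminus, facial or anti selectivity may be poor, or the acid stage may cost the geranyl group. Fallback: the two events are separated and the activation is changed to Lewis-base-activated silicon. The sequence sets out from 10 and 12: SiCl4 (1.2 equiv) with 5 mol% of the chiral bisphosphoramide (CH2)5[N(Me)P(O)(N,N'-dimethyl-1,1'-binaphthyl-2,2'-diamido)]2 (the antipode that delivers to the Si face) and i-Pr2NEt (cat.) in CH2Cl2 at −78 °C. This open-transition-state, anti- and gamma-selective vinylogous aldol addition to aryl aldehydes gives, after aqueous KF/NaHCO3 work-up, the free anti aldol (2R,3R)-3-[3,4-bis(tert-butyldimethylsilyloxy)phenyl]-2-(tert-butyldimethylsilyloxy)-1-[4-(geranyloxy)-2-hydroxycyclohexa-1,3-dien-1-yl]-3-hydroxypropan-1-one F1, which is isolated. Cyclodehydration with pyridinium p-toluenesulfonate and 4 Å MS in CH2Cl2 then comes back to the route at 14.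

Step 10. The quinone may abstract hydride from the allylic O–CH2 of the geranyl ether (oxidative loss of the geranyl group) or from C2–H, or add to the trisubstituted alkenes, in competition with aromatisation. Fallback: the geranyl group is put on after the oxidation. The sequence sets out from 2:
- With allyl alcohol and NaH, 2 gives 3-(allyloxy)cyclohex-2-en-1-one F2.
- Acylation with 7 as in step 5 gives the allyl diketone in its enol form F3.
- Silylation as in steps 6 and 7 gives the mono(trimethylsilyl) enol ether F4 and the allyl diene F5.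
- The key step with 12 gives, through the allyl silyl aldol adduct F6 (not isolated), the 7-allyloxy tetrahydrochromenone F7.
- DDQ, which leaves a simple allyl ether alone, gives the 7-allyloxy chroman-4-one F8.
- Pd(PPh3)4 and morpholine in THF remove the allyl group to give the 7-hydroxy chroman-4-one F9.
- Mitsunobu etherification of this acidic phenol with geraniol 3 (PPh3, DIAD, THF, 0 °C) comes back to the route at 15.

Step 5. The stabilised enolate may add too slowly to the amide, so that proton exchange or O-acylation takes over. Fallback: the acyl group is introduced at the alcohol oxidation level. The sequence sets out from 4: aldol addition of its lithium enolate (LDA, THF, −78 °C) to commercial (tert-butyldimethylsilyloxy)acetaldehyde gives the beta-hydroxy ketone 6-[2-(tert-butyldimethylsilyloxy)-1-hydroxyethyl]-3-(geranyloxy)cyclohex-2-en-1-one F10 as a mixture of diastereomers. Oxidation with Dess–Martin periodinane (NaHCO3, CH2Cl2, rt) comes back to the route at 8.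

**Further compounds**

F1 | step 9 | (2R,3R)-3-[3,4-bis(tert-butyldimethylsilyloxy)phenyl]-2-(tert-butyldimethylsilyloxy)-1-[4-(geranyloxy)-2-hydroxycyclohexa-1,3-dien-1-yl]-3-hydroxypropan-1-one | CC(C)=CCC/C(C)=C/COC1=CC(O)=C(CC1)C(=O)[C@H](O[Si](C)(C)C(C)(C)C)[C@H](O)c1ccc(O[Si](C)(C)C(C)(C)C)c(O[Si](C)(C)C(C)(C)C)c1
F2 | step 10 | 3-(allyloxy)cyclohex-2-en-1-one | C=CCOC1=CC(=O)CCC1
F3 | step 10 | 1-[4-(allyloxy)-2-hydroxycyclohexa-1,3-dien-1-yl]-2-(tert-butyldimethylsilyloxy)ethan-1-one | C=CCOC1=CC(O)=C(CC1)C(=O)CO[Si](C)(C)C(C)(C)C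
F4 | step 10 | 1-[4-(allyloxy)-2-(trimethylsilyloxy)cyclohexa-1,3-dien-1-yl]-2-(tert-butyldimethylsilyloxy)ethan-1-one | C=CCOC1=CC(O[Si](C)(C)C)=C(CC1)C(=O)CO[Si](C)(C)C(C)(C)C
F5 | step 10 | 4-(allyloxy)-1-[(Z)-2-(tert-butyldimethylsilyloxy)-1-(trimethylsilyloxy)ethenyl]-2-(trimethylsilyloxy)cyclohexa-1,3-diene | C=CCOC1=CC(O[Si](C)(C)C)=C(CC1)/C(O[Si](C)(C)C)=C/O[Si](C)(C)C(C)(C)C
F6 | step 10 | (2R,3R)-1-[4-(allyloxy)-2-(trimethylsilyloxy)cyclohexa-1,3-dien-1-yl]-3-[3,4-bis(tert-butyldimethylsilyloxy)phenyl]-2-(tert-butyldimethylsilyloxy)-3-(trimethylsilyloxy)propan-1-one | C=CCOC1=CC(O[Si](C)(C)C)=C(CC1)C(=O)[C@H](O[Si](C)(C)C(C)(C)C)[C@H](O[Si](C)(C)C)c1ccc(O[Si](C)(C)C(C)(C)C)c(O[Si](C)(C)C(C)(C)C)c1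
F7 | step 10 | (2R,3R)-7-(allyloxy)-2-[3,4-bis(tert-butyldimethylsilyloxy)phenyl]-3-(tert-butyldimethylsilyloxy)-2,3,5,6-tetrahydro-4H-chromen-4-one | C=CCOC1=CC2=C(CC1)C(=O)[C@H](O[Si](C)(C)C(C)(C)C)[C@@H](c1ccc(O[Si](C)(C)C(C)(C)C)c(O[Si](C)(C)C(C)(C)C)c1)O2
F8 | step 10 | (2R,3R)-7-(allyloxy)-2-[3,4-bis(tert-butyldimethylsilyloxy)phenyl]-3-(tert-butyldimethylsilyloxy)chroman-4-one | C=CCOc1ccc2c(c1)O[C@H](c1ccc(O[Si](C)(C)C(C)(C)C)c(O[Si](C)(C)C(C)(C)C)c1)[C@@H](O[Si](C)(C)C(C)(C)C)C2=O
F9 | step 10 | (2R,3R)-2-[3,4-bis(tert-butyldimethylsilyloxy)phenyl]-3-(tert-butyldimethylsilyloxy)-7-hydroxychroman-4-one | Oc1ccc2c(c1)O[C@H](c1ccc(O[Si](C)(C)C(C)(C)C)c(O[Si](C)(C)C(C)(C)C)c1)[C@@H](O[Si](C)(C)C(C)(C)C)C2=O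
F10 | step 5 | 6-[2-(tert-butyldimethylsilyloxy)-1-hydroxyethyl]-3-(geranyloxy)cyclohex-2-en-1-one (mixture of diastereomers) | CC(C)=CCC/C(C)=C/COC1=CC(=O)C(CC1)C(O)CO[Si](C)(C)C(C)(C)C
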